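Assumption: the SMILES has no stereocentre and no hindered axis (all four diaryl ethers rotate freely), so the target is achiral, no step needs stereocontrol and no step creates a stereocentre. Rings are labelled A to E from the 2,4,6-trihydroxyphenoxy end (A) to the 3,4,5-trihydroxyphenoxy end (E).

## Retrosynthetic overview

1. No ring is built. All five benzene rings are bought as 1,2,3-trioxygenated arenes. Every oxygen at a "5-position" (two OH, two ether O) is added later through sterically governed Ir C–H borylation, instead of coupling five fully oxygenated monomers by iterative Ullmann reactions.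
2. Target ⇒ tenfold O-demethylation ⇒ bis-phenol ⇒ key step: twofold late-stage C–H borylation/oxidation at the only two unhindered C–H bonds (para positions of rings A and C) ⇒ "bis-deoxy" pentamer.
3. Pentamer ⇒ cut at the C–O–D ether (Chan–Lam–Evans) ⇒ trimer phenol A–B–C plus dimer boronic acid D–E.
4. Ring C is 2-fluoro-6-methoxybenzaldehyde. Its CHO first activates the SNAr that makes the B–O–C ether, then becomes the phenol oxygen of the C–O–D ether (Baeyer–Villiger/Dakin).
5. Hidden symmetry: A–B and D–E are the same dimer (syringol plus 3,4,5-trimethoxyphenylboronic acid). C–H borylation turns it into D–E, and cleavage of its central OMe turns it into A–B. Joining order: dimer (D–E ≡ A–B), then B–C, then C–D.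

## Route

Step 1
Reactants: 1 3,4,5-trimethoxyphenylboronic acid; 2 2,6-dimethoxyphenol (syringol)
Product: 3 1,3-dimethoxy-2-(3,4,5-trimethoxyphenoxy)benzene
Conditions: 1 (1.5 equiv), Cu(OAc)2 (2 equiv), pyridine (5 equiv), 4 Å MS, CH2Cl2, dry air, rt, 48 h
Reagents that add atoms: none
Why: In this Chan–Lam–Evans oxidative O-arylation the Cu(II) phenoxide transmetalates with an ortho-unhindered boronic acid and reductively eliminates from Cu(III) at room temperature, so the steric load sits only on the phenol partner, which this coupling tolerates, and excess boronic acid under air rather than O2 keeps arylation ahead of phenol oxidation.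

Step 2
Reactants: 3 1,3-dimethoxy-2-(3,4,5-trimethoxyphenoxy)benzene
Product: 5 [3,5-dimethoxy-4-(3,4,5-trimethoxyphenoxy)phenyl]boronic acid, via pinacol boronate 4 (not isolated)
Conditions: [Ir(OMe)(cod)]2 (1.5 mol %), dtbpy (3 mol %), B2pin2 (1.0 equiv), THF, 80 °C; evaporate; then NaIO4 (3 equiv), THF/H2O 4:1, 1 M HCl (cat.), rt
Reagents that add atoms: bis(pinacolato)diboron, CC1(C)OB(OC1(C)C)B1OC(C)(C)C(C)(C)O1; water, O
Why: Sterically governed Ir-catalysed C–H borylation (Ishiyama–Miyaura–Hartwig) attacks only a C–H with no ortho substituent, and 3 has exactly one (para to the aryloxy group, a site electrophilic substitution cannot reach), after which periodate cleavage of the pinacol ester frees the boronic acid in the same pot.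

Step 3
Reactants: 3 1,3-dimethoxy-2-(3,4,5-trimethoxyphenoxy)benzene
Product: 6 4-(2,6-dimethoxyphenoxy)-2,6-dimethoxyphenol
Conditions: BCl3 (1.2 equiv, 1 M in CH2Cl2), CH2Cl2, −10 °C → rt; H2O quench
Reagents that add atoms: none
Why: Lewis-acid aryl methyl ether cleavage with BCl3 selects the most hindered methoxy group, because the central OMe of the 1,2,3-trimethoxy ring is twisted out of conjugation and is therefore the most basic oxygen and chelatable with a neighbour, whereas the two OMe groups of the other ring lie in plane and flank only a non-basic diaryl ether oxygen.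

Step 4
Reactants: 6 4-(2,6-dimethoxyphenoxy)-2,6-dimethoxyphenol; 7 2-fluoro-6-methoxybenzaldehyde
Product: 8 2-[4-(2,6-dimethoxyphenoxy)-2,6-dimethoxyphenoxy]-6-methoxybenzaldehyde
Conditions: 7 (1.3 equiv), K2CO3 (2 equiv), DMF, 120 °C, Ar, 16 h
Reagents that add atoms: none
Why: This SNAr (addition–elimination) works because the ortho-formyl group stabilises the Meisenheimer adduct, fluoride is the best leaving group for a rate-limiting addition, the methoxy group is meta to the reacting carbon and does not deactivate it, and all other ethers are inert to carbonate.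

Step 5
Reactants: 8 2-[4-(2,6-dimethoxyphenoxy)-2,6-dimethoxyphenoxy]-6-methoxybenzaldehyde
Product: 10 2-[4-(2,6-dimethoxyphenoxy)-2,6-dimethoxyphenoxy]-6-methoxyphenol, via aryl formate 9 (not isolated)
Conditions: mCPBA (1.4 equiv), CH2Cl2, 0 °C → rt; aqueous wash; then K2CO3 (cat.), MeOH, rt
Reagents that add atoms: mCPBA, OOC(=O)c1cccc(Cl)c1
Why: In this Baeyer–Villiger (Dakin-type) oxidation the electron-rich 2,6-dioxygenated aryl group migrates in the Criegee adduct in preference to hydride, and mild methanolysis of the resulting formate frees the phenol exactly where the C–O–D ether is needed.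

Step 6
Reactants: 10 2-[4-(2,6-dimethoxyphenoxy)-2,6-dimethoxyphenoxy]-6-methoxyphenol; 5 [3,5-dimethoxy-4-(3,4,5-trimethoxyphenoxy)phenyl]boronic acid
Product: 11 1-[4-(2,6-dimethoxyphenoxy)-2,6-dimethoxyphenoxy]-2-[3,5-dimethoxy-4-(3,4,5-trimethoxyphenoxy)phenoxy]-3-methoxybenzene
Conditions: 5 (1.5 equiv), Cu(OAc)2 (2 equiv), pyridine (5 equiv), 4 Å MS, CH2Cl2, dry air, rt, 72 h
Reagents that add atoms: none
Why: This Chan–Lam–Evans coupling is the convergent union, and as in the thyroxine-type cases a di-ortho-substituted phenol is arylated at room temperature because the boron partner has two ortho hydrogens, while the neutral conditions leave all ten methyl ethers and three diaryl ethers untouched.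

Step 7
Reactants: 11 1-[4-(2,6-dimethoxyphenoxy)-2,6-dimethoxyphenoxy]-2-[3,5-dimethoxy-4-(3,4,5-trimethoxyphenoxy)phenoxy]-3-methoxybenzene
Product: 13 3-[4-(4-hydroxy-2,6-dimethoxyphenoxy)-2,6-dimethoxyphenoxy]-4-[3,5-dimethoxy-4-(3,4,5-trimethoxyphenoxy)phenoxy]-5-methoxyphenol, via bis(pinacol boronate) 12 (not isolated)
Conditions: [Ir(OMe)(cod)]2 (5 mol %), 3,4,7,8-tetramethyl-1,10-phenanthroline (10 mol %), B2pin2 (3 equiv), THF, 80 °C, 24 h; evaporate; then 30 % aq H2O2, NaHCO3 buffer, THF/H2O, 0 °C → rt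
Reagents that add atoms: bis(pinacolato)diboron, CC1(C)OB(OC1(C)C)B1OC(C)(C)C(C)(C)O1; hydrogen peroxide, OO
Why: In this one-pot twofold C–H borylation/oxidation (late-stage C–H hydroxylation) only two of the twelve aromatic C–H bonds of 11 have no ortho substituent (C4 of ring A and C5 of ring C, each the 5-position of a 1,2,3-trisubstituted ring), so steric control places boron exactly where the two missing hydroxyls belong, and the 1,2-aryl shift of the boron hydroperoxide adduct replaces B by O at the same carbon.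

Step 8
Reactants: 13 3-[4-(4-hydroxy-2,6-dimethoxyphenoxy)-2,6-dimethoxyphenoxy]-4-[3,5-dimethoxy-4-(3,4,5-trimethoxyphenoxy)phenoxy]-5-methoxyphenol
Product: 14 CNP0227069.0 (target, dodecahydroxy pentamer)
Conditions: BBr3 (25 equiv, 1 M in CH2Cl2), CH2Cl2, −78 °C → rt, 24 h, Ar; ice-water quench; EtOAc; Sephadex LH-20 with degassed MeOH
Reagents that add atoms: none
Why: Exhaustive BBr3 aryl methyl ether cleavage proceeds by bromide SN2 attack at the methyl carbon of each O–B complex, which removes all ten methyl groups while the four diaryl ethers, having no sp3 carbon to attack, survive, and oxygen-free work-up protects the polyphenol.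

## Compound list

1 | 3,4,5-trimethoxyphenylboronic acid | COc1cc(B(O)O)cc(OC)c1OC | starting material
2 | 2,6-dimethoxyphenol (syringol) | COc1cccc(OC)c1O | starting material
3 | 1,3-dimethoxy-2-(3,4,5-trimethoxyphenoxy)benzene (common dimer) | COc1cccc(OC)c1Oc1cc(OC)c(OC)c(OC)c1 | intermediate
4 | 2-[3,5-dimethoxy-4-(3,4,5-trimethoxyphenoxy)phenyl]-4,4,5,5-tetramethyl-1,3,2-dioxaborolane | COc1cc(B2OC(C)(C)C(C)(C)O2)cc(OC)c1Oc1cc(OC)c(OC)c(OC)c1 | intermediate (not isolated)
5 | [3,5-dimethoxy-4-(3,4,5-trimethoxyphenoxy)phenyl]boronic acid (D–E) | COc1cc(B(O)O)cc(OC)c1Oc1cc(OC)c(OC)c(OC)c1 | intermediate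
6 | 4-(2,6-dimethoxyphenoxy)-2,6-dimethoxyphenol (A–B) | COc1cccc(OC)c1Oc1cc(OC)c(O)c(OC)c1 | intermediate
7 | 2-fluoro-6-methoxybenzaldehyde (ring C) | COc1cccc(F)c1C=O | starting material
8 | 2-[4-(2,6-dimethoxyphenoxy)-2,6-dimethoxyphenoxy]-6-methoxybenzaldehyde | COc1cccc(OC)c1Oc1cc(OC)c(Oc2cccc(OC)c2C=O)c(OC)c1 | intermediate
9 | 2-[4-(2,6-dimethoxyphenoxy)-2,6-dimethoxyphenoxy]-6-methoxyphenyl formate | COc1cccc(OC)c1Oc1cc(OC)c(Oc2cccc(OC)c2OC=O)c(OC)c1 | intermediate (not isolated)
10 | 2-[4-(2,6-dimethoxyphenoxy)-2,6-dimethoxyphenoxy]-6-methoxyphenol (A–B–C) | COc1cccc(OC)c1Oc1cc(OC)c(Oc2cccc(OC)c2O)c(OC)c1 | intermediate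
11 | 1-[4-(2,6-dimethoxyphenoxy)-2,6-dimethoxyphenoxy]-2-[3,5-dimethoxy-4-(3,4,5-trimethoxyphenoxy)phenoxy]-3-methoxybenzene (bis-deoxy pentamer, ten OMe) | COc1cccc(OC)c1Oc1cc(OC)c(Oc2cccc(OC)c2Oc2cc(OC)c(Oc3cc(OC)c(OC)c(OC)c3)c(OC)c2)c(OC)c1 | intermediate
12 | bis(pinacol boronate) of 11 (Bpin at C4 of ring A and at C5 of ring C) | COc1cc(B2OC(C)(C)C(C)(C)O2)cc(OC)c1Oc1cc(OC)c(Oc2cc(B3OC(C)(C)C(C)(C)O3)cc(OC)c2Oc2cc(OC)c(Oc3cc(OC)c(OC)c(OC)c3)c(OC)c2)c(OC)c1 | intermediate (not isolated)
13 | 3-[4-(4-hydroxy-2,6-dimethoxyphenoxy)-2,6-dimethoxyphenoxy]-4-[3,5-dimethoxy-4-(3,4,5-trimethoxyphenoxy)phenoxy]-5-methoxyphenol | COc1cc(O)cc(OC)c1Oc1cc(OC)c(Oc2cc(O)cc(OC)c2Oc2cc(OC)c(Oc3cc(OC)c(OC)c(OC)c3)c(OC)c2)c(OC)c1 | intermediate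
14 | CNP0227069.0 (achiral) | Oc1cc(O)c(Oc2cc(O)c(Oc3cc(O)cc(O)c3Oc3cc(O)c(Oc4cc(O)c(O)c(O)c4)c(O)c3)c(O)c2)c(O)c1 | target

## Step count and risks

Total step count: 8.
Longest linear sequence: 7 (steps 1, 3, 4, 5, 6, 7 and 8). Step 2 is the side branch from the same dimer 3.

**Most likely to fail, first: step 6.** Phenol 10 is bulky, di-ortho-substituted and electron-rich with a free para position. Cu(II)/amine/air may therefore oxidise it, or 5 may be protodeboronated or oxidised, faster than the ether forms.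

The fallback sets out from 4 (together with 10) and comes back at 11. It abandons the oxidative boron coupling for a halide coupling under inert gas. Boronate 4 is isolated after the borylation of step 2 and ipso-iodinated (CuI cat., 1,10-phenanthroline, KI, MeOH/H2O, air, 80 °C) to 5-iodo-1,3-dimethoxy-2-(3,4,5-trimethoxyphenoxy)benzene F1. F1 is then joined to 10 by a Cu(I) Ullmann-type etherification developed for hindered phenols (CuI, picolinic acid, K3PO4, DMSO, 90 °C, Ar) to give 11.

**Second: step 3.** BCl3 must pick one of five OMe groups, and over-cleavage to a catechol or attack on the other ring would erode the yield.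

The fallback sets out from 2 and comes back at 6. It carries the ring-B phenol as an orthogonal benzyl ether instead of differentiating methyl ethers afterwards.

- Part of 2 is para-brominated (NBS, CHCl3/MeOH, −45 °C) to 4-bromo-2,6-dimethoxyphenol F2, which can also be bought.
- F2 is benzylated (BnBr, K2CO3, acetone, reflux) to 2-(benzyloxy)-5-bromo-1,3-dimethoxybenzene F3.
- F3 is coupled with more 2 (CuI, picolinic acid, K3PO4, DMSO, 100 °C, Ar) to 2-(benzyloxy)-5-(2,6-dimethoxyphenoxy)-1,3-dimethoxybenzene F4.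
- Hydrogenolysis of F4 (H2, Pd/C, EtOAc, rt) gives 6.

**Third: step 7.** Two borylations are needed on a very electron-rich molecule of about 750 Da. They may stop at the mono stage, and the product phenols are sensitive to the oxidant.

The fallback sets out from 4 (and later uses 5) and comes back at 14. It installs both oxygens at fragment level, where the borylation is already proven or not needed.

- 4 is oxidised (30 % H2O2, THF/H2O) to 3,5-dimethoxy-4-(3,4,5-trimethoxyphenoxy)phenol F5.
- F5 is methylated (MeI, K2CO3, acetone) to 1,3,5-trimethoxy-2-(3,4,5-trimethoxyphenoxy)benzene F6.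
- BCl3 as in step 3 gives 2,6-dimethoxy-4-(2,4,6-trimethoxyphenoxy)phenol F7.
- Ring C now comes from commercial 1-fluoro-3,5-dimethoxybenzene F8, which Vilsmeier–Haack formylation (POCl3, DMF) converts into 2-fluoro-4,6-dimethoxybenzaldehyde F9.
- SNAr of F7 on F9 as in step 4 gives 2-[2,6-dimethoxy-4-(2,4,6-trimethoxyphenoxy)phenoxy]-4,6-dimethoxybenzaldehyde F10.
- mCPBA converts F10 into 2-[2,6-dimethoxy-4-(2,4,6-trimethoxyphenoxy)phenoxy]-4,6-dimethoxyphenyl formate F11.
- Methanolysis of F11 gives 2-[2,6-dimethoxy-4-(2,4,6-trimethoxyphenoxy)phenoxy]-4,6-dimethoxyphenol F12.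
- Coupling of F12 with 5 as in step 6 gives the dodeca-O-methyl ether of the target F13.
- BBr3 as in step 8 converts F13 into 14.

## Further compounds

F1 | step 6 | 5-iodo-1,3-dimethoxy-2-(3,4,5-trimethoxyphenoxy)benzene | COc1cc(I)cc(OC)c1Oc1cc(OC)c(OC)c(OC)c1
F2 | step 3 | 4-bromo-2,6-dimethoxyphenol | COc1cc(Br)cc(OC)c1O
F3 | step 3 | 2-(benzyloxy)-5-bromo-1,3-dimethoxybenzene | COc1cc(Br)cc(OC)c1OCc1ccccc1
F4 | step 3 | 2-(benzyloxy)-5-(2,6-dimethoxyphenoxy)-1,3-dimethoxybenzene | COc1cccc(OC)c1Oc1cc(OC)c(OCc2ccccc2)c(OC)c1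
F5 | step 7 | 3,5-dimethoxy-4-(3,4,5-trimethoxyphenoxy)phenol | COc1cc(O)cc(OC)c1Oc1cc(OC)c(OC)c(OC)c1
F6 | step 7 | 1,3,5-trimethoxy-2-(3,4,5-trimethoxyphenoxy)benzene | COc1cc(OC)c(Oc2cc(OC)c(OC)c(OC)c2)c(OC)c1
F7 | step 7 | 2,6-dimethoxy-4-(2,4,6-trimethoxyphenoxy)phenol | COc1cc(OC)c(Oc2cc(OC)c(O)c(OC)c2)c(OC)c1
F8 | step 7 | 1-fluoro-3,5-dimethoxybenzene | COc1cc(F)cc(OC)c1
F9 | step 7 | 2-fluoro-4,6-dimethoxybenzaldehyde | COc1cc(F)c(C=O)c(OC)c1
F10 | step 7 | 2-[2,6-dimethoxy-4-(2,4,6-trimethoxyphenoxy)phenoxy]-4,6-dimethoxybenzaldehyde | COc1cc(OC)c(Oc2cc(OC)c(Oc3cc(OC)cc(OC)c3C=O)c(OC)c2)c(OC)c1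
F11 | step 7 | 2-[2,6-dimethoxy-4-(2,4,6-trimethoxyphenoxy)phenoxy]-4,6-dimethoxyphenyl formate | COc1cc(OC)c(Oc2cc(OC)c(Oc3cc(OC)cc(OC)c3OC=O)c(OC)c2)c(OC)c1
F12 | step 7 | 2-[2,6-dimethoxy-4-(2,4,6-trimethoxyphenoxy)phenoxy]-4,6-dimethoxyphenol | COc1cc(OC)c(Oc2cc(OC)c(Oc3cc(OC)cc(OC)c3O)c(OC)c2)c(OC)c1
F13 | step 7 | dodeca-O-methyl ether of the target | COc1cc(OC)c(Oc2cc(OC)c(Oc3cc(OC)cc(OC)c3Oc3cc(OC)c(Oc4cc(OC)c(OC)c(OC)c4)c(OC)c3)c(OC)c2)c(OC)c1
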